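**Assumption:** the target SMILES has no stereocentres (the molecule is achiral), so there is no configuration to set or protect.

## Retrosynthetic overview

1. Target ⇐ global hydrogenolysis of a benzyl ester/benzyl ether protected diaryl ether (12).
2. Key disconnection: the aryl–CH2 bond of the 3-oxopentyl arm, made late by adding an aryl radical (from bromide 10) to ethyl vinyl ketone.
3. The diaryl ether C–O bond comes from a desymmetrising copper-catalysed mono-etherification of the symmetric dibromide 9 with the hindered OH of hydroquinone 5. One bromine makes the ether; the other is kept as the radical handle.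
4. Ring A is the only ring built: a silyloxyfuran/ynoate Diels–Alder with ring-opening aromatisation gives the fully substituted hydroquinone in one step.
5. Ring B is a purchased benzene (1,3-dibromobenzene), decorated by directed lithiation and C–H borylation/oxidation.

## Route

**Step 1**
Reactants: 1, methyl tetronate (4-methoxyfuran-2(5H)-one)
Product: 2, 4-methoxy-2-(trimethylsilyloxy)furan
Conditions: LDA, THF, −78 °C; TMSCl, −78 → 0 °C; used directly
Reagents that add atoms: chlorotrimethylsilane, C[Si](C)(C)Cl
Why: γ-deprotonation (C5) of the vinylogous ester and O-silylation of the dienolate give the aromatic 2-silyloxyfuran (silyl dienol ether formation).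

**Step 2**
Reactants: 3, hept-1-yne
Product: 4, benzyl oct-2-ynoate
Conditions: n-BuLi, THF, −78 °C; CO2 (g), → rt; then DMF, BnBr, 50 °C (one pot)
Reagents that add atoms: carbon dioxide, O=C=O; benzyl bromide, BrCc1ccccc1
Why: carboxylation of the lithium acetylide followed by SN2 O-benzylation of the carboxylate gives the ynoate with the acid already protected as a hydrogenolysable ester.

**Step 3**
Reactants: 2 (1.5 equiv); 4
Product: 5, benzyl 3,6-dihydroxy-4-methoxy-2-pentylbenzoate (6-OH ortho to the ester and H-bonded; 3-OH flanked by OMe and pentyl)
Conditions: toluene, 100 °C, sealed tube, Ar; then 1 M HCl, THF, rt, under N2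
Reagents that add atoms: none
Why: Diels–Alder of a 2-silyloxyfuran with an acetylenic ester followed by oxa-bridge opening and aromatisation (silyloxyfuran hydroquinone synthesis); the nucleophilic furan C5 (γ-carbon of the silyl dienolate, reinforced by the 4-OMe) bonds to the ynoate β-carbon, so the former ring oxygen becomes the OH between OMe and pentyl and the silyloxy carbon becomes the OH ortho to the ester.

**Step 4**
Reactants: 6, 1,3-dibromobenzene
Product: 7, methyl 2,6-dibromobenzoate
Conditions: LDA, THF, −78 °C, 1 h; cannulate into ClCO2Me (3 equiv), THF, −78 °C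
Reagents that add atoms: methyl chloroformate, COC(=O)Cl
Why: LDA removes the most acidic proton (C2, flanked by both bromines; directed ortho-metalation) and the aryllithium, stable at −78 °C, is acylated by the chloroformate.

**Step 5**
Reactants: 7
Product: 8, methyl 2,6-dibromo-4-hydroxybenzoate
Conditions: [Ir(OMe)(cod)]2 (1.5 mol%), dtbpy (3 mol%), B2pin2, THF, 80 °C; then Oxone, acetone–H2O, rt (one pot)
Reagents that add atoms: Oxone (potassium peroxymonosulfate), [K+].[O-]S(=O)(=O)OO, supplies the phenol oxygen (boron from B2pin2 does not remain)
Why: sterically controlled Ir-catalysed C–H borylation occurs only at C4, the one C–H with no ortho substituent, and ipso-oxidation of the boronate gives the phenol (one-pot borylation/oxidation); aryl bromides and the ester are tolerated.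

**Step 6**
Reactants: 8
Product: 9, methyl 4-(benzyloxy)-2,6-dibromobenzoate
Conditions: BnBr, K2CO3, DMF, rt
Reagents that add atoms: benzyl bromide, BrCc1ccccc1
Why: Williamson etherification of the only phenol; this stops the ring-B phenoxide from deactivating or self-coupling in the next step.

**Step 7**
Reactants: 5 (1.0 equiv); 9 (2.5 equiv, excess recovered)
Product: 10, benzyl 3-[5-(benzyloxy)-3-bromo-2-(methoxycarbonyl)phenoxy]-6-hydroxy-4-methoxy-2-pentylbenzoate
Conditions: CuI (10 mol%), picolinic acid (20 mol%), K3PO4 (2.5 equiv), degassed DMSO, 85 °C, Ar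
Reagents that add atoms: none
Why: Ullmann diaryl ether synthesis on an ortho-ester-activated aryl bromide with a ligand system suited to 2,6-disubstituted phenols; the non-chelated, electron-rich 3-O phenoxide should react in preference to the ester-chelated 6-OH, and excess symmetric dibromide gives mono-substitution.

**Step 8 (key step)**
Reactants: 10; 11, ethyl vinyl ketone (pent-1-en-3-one, 10 equiv)
Product: 12, benzyl 3-[5-(benzyloxy)-2-(methoxycarbonyl)-3-(3-oxopentyl)phenoxy]-6-hydroxy-4-methoxy-2-pentylbenzoate
Conditions: 10-phenylphenothiazine (5 mol%), i-Pr2NEt (3 equiv), MeCN–H2O (9:1), 390 nm LEDs, rt, degassed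
Reagents that add atoms: none
Why: the strongly reducing excited photocatalyst cleaves the ester-activated C–Br bond by single-electron transfer, the σ-aryl radical adds to the β-carbon of the enone (about 10^8 M⁻¹ s⁻¹, faster than H-abstraction from the amine at this enone concentration), and the α-keto radical is reduced and protonated (photoredox aryl-radical Giese addition, i.e. reductive Meerwein-type hydroarylation); the benzyl groups, esters and chelated phenol are inert, and the ketone is introduced only after the basic coupling step.

**Step 9**
Reactants: 12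
Product: 13, epiphorellic acid 2 (6-hydroxy-3-[5-hydroxy-2-(methoxycarbonyl)-3-(3-oxopentyl)phenoxy]-4-methoxy-2-pentylbenzoic acid)
Conditions: H2 (1 atm), 10% Pd/C, EtOAc, rt
Reagents that add atoms: none
Why: hydrogenolysis removes the benzyl ester and the benzyl ether together, leaving the methyl ester, aliphatic ketone and diaryl ether untouched; neutral room-temperature conditions avoid decarboxylation of the salicylic acid.

## Compound list

1 | methyl tetronate (4-methoxyfuran-2(5H)-one) | COC1=CC(=O)OC1 | starting material
2 | 4-methoxy-2-(trimethylsilyloxy)furan | COc1coc(O[Si](C)(C)C)c1 | intermediate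
3 | hept-1-yne | CCCCCC#C | starting material
4 | benzyl oct-2-ynoate | CCCCCC#CC(=O)OCc1ccccc1 | intermediate
5 | benzyl 3,6-dihydroxy-4-methoxy-2-pentylbenzoate | CCCCCc1c(O)c(OC)cc(O)c1C(=O)OCc1ccccc1 | intermediate
6 | 1,3-dibromobenzene | Brc1cccc(Br)c1 | starting material
7 | methyl 2,6-dibromobenzoate | COC(=O)c1c(Br)cccc1Br | intermediate
8 | methyl 2,6-dibromo-4-hydroxybenzoate | COC(=O)c1c(Br)cc(O)cc1Br | intermediate
9 | methyl 4-(benzyloxy)-2,6-dibromobenzoate | COC(=O)c1c(Br)cc(OCc2ccccc2)cc1Br | intermediate
10 | benzyl 3-[5-(benzyloxy)-3-bromo-2-(methoxycarbonyl)phenoxy]-6-hydroxy-4-methoxy-2-pentylbenzoate | CCCCCc1c(Oc2cc(OCc3ccccc3)cc(Br)c2C(=O)OC)c(OC)cc(O)c1C(=O)OCc1ccccc1 | intermediate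
11 | ethyl vinyl ketone (pent-1-en-3-one) | C=CC(=O)CC | starting material
12 | benzyl 3-[5-(benzyloxy)-2-(methoxycarbonyl)-3-(3-oxopentyl)phenoxy]-6-hydroxy-4-methoxy-2-pentylbenzoate | CCCCCc1c(Oc2cc(OCc3ccccc3)cc(CCC(=O)CC)c2C(=O)OC)c(OC)cc(O)c1C(=O)OCc1ccccc1 | intermediate
13 | epiphorellic acid 2 | CCCCCc1c(Oc2cc(O)cc(CCC(=O)CC)c2C(=O)OC)c(OC)cc(O)c1C(=O)O | target

## Summary

**Total steps:** 9. **Longest linear sequence:** 6 (steps 4–9).

**Steps most likely to fail, with fallbacks**

1. **Step 8 (aryl-radical addition to the enone).** Risks are hydrodebromination to Ar–H and enone oligomerisation. Fallback: reverse the radical polarity. Generate the 3-oxopentyl radical by oxidative ring-opening (β-scission) of 1-ethylcyclopropan-1-ol and capture it with bromide 10 at nickel under metallaphotoredox conditions, forming the same aryl–CH2 bond.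
2. **Step 3 (silyloxyfuran/ynoate cycloaddition).** The β-alkyl ynoate is a sluggish dienophile, and the hydroquinone product is air-sensitive. Fallback: build ring A as the resorcylate instead. React 1,3-dimethoxy-1-(trimethylsilyloxy)buta-1,3-diene (from methyl acetoacetate) with 4 to give benzyl 2-hydroxy-4-methoxy-6-pentylbenzoate, then para-hydroxylate (PhI(OCOCF3)2/H2O, then Na2S2O4) to reach 5.
3. **Step 7 (desymmetrising Ullmann etherification).** Risks are arylation at the chelated OH instead of the hindered one, and oxidation of the hydroquinone by copper. Fallback: switch to metal-free SNAr. Use methyl 4-(benzyloxy)-2-bromo-6-fluorobenzoate (same three-step sequence from 1-bromo-3-fluorobenzene), so the hindered phenoxide displaces fluoride and the bromine is kept for step 8.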